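The cyclohexene is closed last, on a preformed trans-2,3-disubstituted cyclopentane, by joining C1 (methyl-bearing vinyl carbon) to C6 (ring CH carrying the triene). The key step is a gold-catalysed 6-endo-dig carbocyclization: the silyl enol ether of an aldehyde at C11 (first triene carbon) attacks, through C6, a propynyl group (C1≡C2) sitting on ring-fusion carbon C3. One operation gives the six-membered ring, the C1=C2 alkene and the C6 stereocentre. It exploits the 2-methylcyclohex-2-ene-1-carbaldehyde pattern C2=C1(Me)–C6–C11 and the trans ring fusion, which rules out 5-exo closure. The aldehyde becomes an alkyne, and a (Z)-enediyne joined to the side chain is reduced to the Z,Z,Z-triene.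

Key step: step 12

Numbering used here: ring carbons C1 (C–Me, vinyl), C2 (vinyl CH), C3 and C4 (ring-fusion CH, C3 next to C2), C5 (CH bearing the carbinol), C6 (CH bearing the triene), C7 (CMe2), C8 (CH2), C9 (C(Me)OH); C10 is the benzylic carbinol carbon; the side chain runs C11 to C25 from the ring to CO2H (C17 and C19 carbinols, C18 CHMe, C22 C–Me).

Assumption: for each chiral catalyst or reagent in steps 1, 16 and 18 the antipode named is the one whose accepted transition-state model gives the configuration drawn; should the sense be opposite, the mirror-image catalyst or reagent is used.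

**Core fragment**

Step 1
Reactants: 1 4,4-dimethylcyclopent-2-en-1-one; 2 tert-butyl[(1-methoxyethenyl)oxy]dimethylsilane
Product: 3 methyl 2-[(1R)-3-(TBS-oxy)-5,5-dimethylcyclopent-2-en-1-yl]acetate
Conditions: chiral oxazaborolidinium triflimide [(S)-B-(o-tolyl)oxazaborolidine of α,α-diphenylprolinol + HNTf2, 10 mol %], toluene, −40 °C
Reagents that add atoms: none
Why: Catalytic asymmetric Mukaiyama–Michael addition in which the chiral Lewis acid binds the enone carbonyl and shields one face, so the ketene acetal adds to the open face of the β-carbon to set C4, and silyl transfer leaves the C9 enolate as a regiodefined silyl enol ether.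

Step 2
Reactants: 3 TBS enol ether ester
Product: 4 methyl 2-[(1R)-5,5-dimethyl-3-(triflyloxy)cyclopent-2-en-1-yl]acetate
Conditions: CsF, PhNTf2, DME, rt
Reagents that add atoms: N-phenylbis(trifluoromethanesulfonimide), O=S(=O)(N(c1ccccc1)S(=O)(=O)C(F)(F)F)C(F)(F)F
Why: Fluoride unmasks the regiodefined cesium enolate, which is O-sulfonylated by PhNTf2 (enol triflate formation) without touching C4.

Step 3
Reactants: 4 enol triflate
Product: 5 methyl 2-[(1R)-3,5,5-trimethylcyclopent-2-en-1-yl]acetate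
Conditions: MeZnCl, Pd(PPh3)4 (5 mol %), THF, 60 °C
Reagents that add atoms: methylzinc chloride, C[Zn]Cl
Why: Negishi cross-coupling of the enol triflate installs the C9 methyl group and fixes the trisubstituted C9=C3 alkene, the ester being inert to the organozinc.

Step 4
Reactants: 5 trimethylcyclopentene ester
Product: 7 methyl 2-[(1S,2S,5R)-3,3,5-trimethyl-6-oxabicyclo[3.1.0]hexan-2-yl]acetate, via bromohydrin 6 (not isolated)
Conditions: NBS, acetone/H2O (4:1), 0 °C; then K2CO3, MeOH, rt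
Reagents that add atoms: water, O
Why: Bromohydrin formation then Williamson closure: the bromonium ion forms anti to the C4 side chain, water opens it at the tertiary carbon C9, and the alkoxide displaces bromide with inversion, so the epoxide ends syn to the side chain, which sets the C9 oxygen cis to the C4 substituent.

Step 5
Reactants: 7 epoxy ester; 8 prop-1-yn-1-yllithium
Product: 9 methyl 2-[(1R,2S,3R)-3-hydroxy-3,5,5-trimethyl-2-(prop-1-yn-1-yl)cyclopentyl]acetate
Conditions: BF3·OEt2, THF, −78 °C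
Reagents that add atoms: none
Why: BF3-promoted SN2 opening of the epoxide by the alkynyllithium (Yamaguchi alkynylation) at the secondary carbon C3 with inversion places the propynyl group trans to both the C9 oxygen and the C4 side chain, setting C3, while the ester survives at −78 °C.

Step 6
Reactants: 9 hydroxy ester
Product: 10 methyl 2-[(1R,2S,3R)-3,5,5-trimethyl-2-(prop-1-yn-1-yl)-3-(triethylsilyloxy)cyclopentyl]acetate
Conditions: TESOTf, 2,6-lutidine, CH2Cl2, −78 → 0 °C
Reagents that add atoms: triethylsilyl trifluoromethanesulfonate, CC[Si](CC)(CC)OS(=O)(=O)C(F)(F)F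
Why: Silylation of the hindered tertiary alcohol with the silyl triflate protects C9–OH for the enolate chemistry and prevents lactonization onto the cis side chain.

Step 7
Reactants: 10 TES ether ester
Product: 11 Weinreb amide of 10
Conditions: MeNH(OMe)·HCl, i-PrMgCl, THF, −20 → 0 °C
Reagents that add atoms: N,O-dimethylhydroxylamine hydrochloride, CNOC.Cl
Why: Aminolysis of the ester by the chloromagnesium amide gives the Weinreb amide, which allows a single aryl addition.

Step 8
Reactants: 11 Weinreb amide; 12 (4-bromophenoxy)triisopropylsilane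
Product: 14 aryl ketone 2-[(1R,2S,3R)-cyclopentyl]-1-[4-(triisopropylsilyloxy)phenyl]ethan-1-one, via aryllithium 13 (not isolated)
Conditions: 12, n-BuLi, THF, −78 °C; then 11, −78 → 0 °C; aq. NH4Cl
Reagents that add atoms: none
Why: Bromine–lithium exchange and addition of the aryllithium to the Weinreb amide stop at the chelated tetrahedral intermediate, which collapses to the aryl ketone on work-up (Weinreb ketone synthesis).

Step 9
Reactants: 14 aryl ketone; 15 3-bromoprop-1-ene
Product: 16 (2S)-2-[(1S,2S,3R)-cyclopentyl]-1-aryl-pent-4-en-1-one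
Conditions: KHMDS, THF, −78 °C; then 15, −78 → −40 °C
Reagents that add atoms: none
Why: Alkylation of the Z potassium enolate, in which allylic strain holds C4–H in the enolate plane and the allyl bromide enters anti to the quaternary C7 side, is expected to favour the C5 configuration shown, and C5 stays correctable by base equilibration (α to the aryl ketone) until step 15.

Step 10
Reactants: 16 allyl ketone
Product: 17 (3S)-4-oxo-3-[(1S,2S,3R)-cyclopentyl]-4-aryl-butanal
Conditions: OsO4 (2 mol %), NaIO4, 2,6-lutidine, dioxane/H2O (3:1), rt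
Reagents that add atoms: sodium periodate, [Na+].[O-]I(=O)(=O)=O
Why: Lemieux–Johnson cleavage (dihydroxylation, then periodate cleavage) of the terminal alkene gives the C11 aldehyde, the internal alkyne being inert.

Step 11
Reactants: 17 keto aldehyde
Product: 18 (2R,3Z)-4-(TBS-oxy)-2-[(1S,2S,3R)-cyclopentyl]-1-aryl-but-3-en-1-one
Conditions: TBSOTf, Et3N, CH2Cl2, −78 → 0 °C
Reagents that add atoms: tert-butyldimethylsilyl trifluoromethanesulfonate, CC(C)(C)[Si](C)(C)OS(=O)(=O)C(F)(F)F
Why: Soft enolization (O-silylation of the aldehyde, deprotonation at C6 by Et3N) gives the aldehyde-derived silyl enol ether, the α-branched aryl ketone reacting more slowly.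

Step 12
Reactants: 18 silyl enol ether alkyne
Product: 19 (1R,3aS,4R,5S,7aR)-1,3,3,6-tetramethyl-1-(triethylsilyloxy)-4-[4-(triisopropylsilyloxy)benzoyl]-2,3,3a,4,5,7a-hexahydro-1H-indene-5-carbaldehyde
Conditions: [(t-Bu)2(2-biphenylyl)P]Au(NCMe)SbF6 (5 mol %), i-PrOH (2 equiv), CH2Cl2, rt
Reagents that add atoms: none
Why: Cationic monovalent gold activates the methyl-capped alkyne, the enol ether carbon C6 attacks the distal alkyne carbon C1 anti to gold, the oxocarbenium ion gives up its silyl group to i-PrOH, and protodeauration at C2 releases the β,γ-unsaturated aldehyde. The closest known reaction type is the gold-catalysed carbocyclization of silyl enol ethers onto alkynes (Conia-ene type). The six-membered ring closes in the 6-endo-dig mode. The one new stereocentre, C6, is set by a chair-like transition state in which the enol ether terminus and the C5 aroyl group are both pseudo-equatorial, so the formyl group ends trans to C5 in the all-equatorial isomer, which is also the thermodynamic one. The step needs 6-endo over 5-exo closure and C-attack over O-attack of the ketone; the first is secured by the trans arrangement of the propynyl group and side chain on the cyclopentane (5-exo closure would give a trans-fused bicyclo[3.3.0]octane), by the methyl cap that stabilises positive charge at C1 and by the bulky biaryl phosphine, the second by the higher nucleophilicity of the enol ether. C3, C4, C5 and C9 are not touched.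

Step 13
Reactants: 19 bicyclic keto aldehyde
Product: 20 [(1R,3aS,4R,5R,7aR)-5-ethynyl-hexahydroindenyl] aryl ketone
Conditions: dimethyl (1-diazo-2-oxopropyl)phosphonate, K2CO3, MeOH, 0 °C
Reagents that add atoms: dimethyl (1-diazo-2-oxopropyl)phosphonate, CC(=O)C(=[N+]=[N-])P(=O)(OC)OC
Why: Ohira–Bestmann homologation: the diazomethylphosphonate anion formed in the flask adds to the aldehyde, and loss of phosphate and N2 with a 1,2-shift gives the terminal alkyne without changing C6.

Step 14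
Reactants: 20 terminal alkyne; 21 (Z)-1,2-dichloroethene (excess)
Product: 22 [(1R,3aS,4R,5S,7aR)-5-((3Z)-4-chlorobut-3-en-1-ynyl)-hexahydroindenyl] aryl ketone
Conditions: Pd(PPh3)4 (5 mol %), CuI (10 mol %), n-BuNH2, Et2O, rt
Reagents that add atoms: none
Why: Sonogashira coupling with excess dichloroethene stops at the monocoupled (Z)-chloroenyne with retention of the alkene geometry.

Step 15
Reactants: 22 chloroenyne ketone
Product: 23 (S)-benzylic alcohol of 22
Conditions: 2-methyl-CBS-oxazaborolidine (20 mol %, whichever enantiomer leads to the (S)-carbinol), catecholborane, toluene, −78 °C; aq. NaOH work-up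
Reagents that add atoms: none
Why: Corey–Bakshi–Shibata reduction in which the oxazaborolidine delivers hydride to the ketone face that gives the (S)-carbinol (aryl as the large group), setting C10, while catecholborane leaves the alkyne, alkenes and vinyl chloride untouched.

**Side-chain fragment**

Step 16
Reactants: 24 propanal; 25 3-(trimethylsilyl)prop-2-ynal
Product: 26 (2S,3R)-3-hydroxy-2-methyl-5-(trimethylsilyl)pent-4-ynal
Conditions: (S)-α,α-bis[3,5-bis(trifluoromethyl)phenyl]pyrrolidin-2-ylmethanol (10 mol %), DMF, 4 °C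
Reagents that add atoms: none
Why: Enamine-mediated anti-selective cross-aldol reaction of propanal with the non-enolizable ynal, in which the hydrogen-bonded chair-like transition state sets C17 and C18 in the anti relationship.

Step 17
Reactants: 26 aldol
Product: 27 (2S,3R)-3-(TBS-oxy)-2-methyl-5-(trimethylsilyl)pent-4-ynal
Conditions: TBSOTf, 2,6-lutidine, CH2Cl2, −78 °C
Reagents that add atoms: tert-butyldimethylsilyl trifluoromethanesulfonate, CC(C)(C)[Si](C)(C)OS(=O)(=O)C(F)(F)F
Why: Low-temperature silylation protects the β-hydroxy aldehyde against retro-aldol cleavage and elimination without epimerizing C18.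

Step 18
Reactants: 27 silyloxy aldehyde; 28 (+)-B-allyldiisopinocampheylborane
Product: 29 (4R,5R,6R)-6-(TBS-oxy)-5-methyl-8-(trimethylsilyl)oct-1-en-7-yn-4-ol
Conditions: Et2O, −100 → −78 °C; then NaOH, H2O2
Reagents that add atoms: none
Why: Brown allylboration through a Zimmerman–Traxler chair in which the isopinocampheyl groups choose the aldehyde face and override the Felkin preference, giving the 2,3-anti, 1,3-syn alcohol and setting C19.

Step 19
Reactants: 29 homoallylic alcohol
Product: 30 (4R,5R,6R)-4,6-bis(TBS-oxy)-5-methyl-8-(trimethylsilyl)oct-1-en-7-yne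
Conditions: TBSOTf, 2,6-lutidine, CH2Cl2, −78 → 0 °C
Reagents that add atoms: tert-butyldimethylsilyl trifluoromethanesulfonate, CC(C)(C)[Si](C)(C)OS(=O)(=O)C(F)(F)F
Why: Silylation protects the C19 hydroxyl before the olefinations.

Step 20
Reactants: 30 bis-silyl ether; 31 2-methylprop-2-enal (excess)
Product: 32 (2E,5R,6R,7R)-5,7-bis(TBS-oxy)-2,6-dimethyl-9-(trimethylsilyl)non-2-en-8-ynal
Conditions: second-generation Hoveyda–Grubbs catalyst, (H2IMes)Cl2Ru(=CH-C6H4-2-O-i-Pr) (5 mol %), CH2Cl2, 40 °C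
Reagents that add atoms: none
Why: Olefin cross-metathesis of the terminal alkene with methacrolein gives the (E)-2-methyl enal under thermodynamic control, the silyl-capped alkyne being inert to the carbene.

Step 21
Reactants: 32 enal
Product: 33 methyl (2Z,4E,7R,8R,9R)-7,9-bis(TBS-oxy)-4,8-dimethyl-11-(trimethylsilyl)undeca-2,4-dien-10-ynoate
Conditions: (CF3CH2O)2P(O)CH2CO2Me, KHMDS, 18-crown-6, THF, −78 °C
Reagents that add atoms: methyl bis(2,2,2-trifluoroethyl)phosphonoacetate, COC(=O)CP(=O)(OCC(F)(F)F)OCC(F)(F)F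
Why: Still–Gennari modification of the Horner–Wadsworth–Emmons olefination gives the (2Z)-enoate under kinetic control.

Step 22
Reactants: 33 dienoate
Product: 34 (2Z,4E,7R,8R,9R)-7,9-bis(TBS-oxy)-4,8-dimethylundeca-2,4-dien-10-ynoic acid
Conditions: LiOH·H2O, THF/MeOH/H2O, 0 °C → rt; then aq. HCl to pH 4
Reagents that add atoms: lithium hydroxide, [Li+].[OH-]
Why: Hydroxide saponifies the methyl ester and cleaves the alkynyl C–Si bond in one operation, leaving the secondary silyl ethers and the diene geometry intact.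

**Fragment union and end game**

Step 23
Reactants: 23 chloroenyne alcohol; 34 alkyne acid
Product: 35 (Z)-enediyne acid (C11≡C12–C13H=C14H–C15≡C16)
Conditions: Pd(PPh3)4 (5 mol %), CuI (10 mol %), piperidine, THF, rt
Reagents that add atoms: none
Why: Sonogashira coupling of the vinyl chloride with the terminal alkyne joins the fragments with retention of the Z geometry, the free hydroxyl and carboxylate being tolerated.

Step 24
Reactants: 35 enediyne acid
Product: 36 tetrasilylated (11Z,13Z,15Z)-triene acid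
Conditions: Zn(Cu/Ag) [Zn dust, Cu(OAc)2, AgNO3], MeOH/H2O (1:1), rt, dark
Reagents that add atoms: none
Why: Boland reduction, in which activated zinc reduces only the two alkynes conjugated to the central alkene by syn addition of hydrogen, gives the Z,Z,Z-triene and leaves the other alkenes alone.

Step 25
Reactants: 36 silylated triene acid
Product: 37 target
Conditions: TBAF, AcOH (1:1), THF, 0 °C → rt
Reagents that add atoms: none
Why: Buffered fluoride cleaves the aryl, tertiary and secondary silyl ethers to release the target without acid that could ionize the p-hydroxybenzylic alcohol.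

**Compound list**

1 | 4,4-dimethylcyclopent-2-en-1-one | O=C1C=CC(C)(C)C1 | starting material
2 | tert-butyl[(1-methoxyethenyl)oxy]dimethylsilane | COC(=C)O[Si](C)(C)C(C)(C)C | starting material
3 | methyl 2-[(1R)-3-[(tert-butyldimethylsilyl)oxy]-5,5-dimethylcyclopent-2-en-1-yl]acetate | COC(=O)C[C@@H]1C=C(O[Si](C)(C)C(C)(C)C)CC1(C)C | intermediate
4 | methyl 2-[(1R)-5,5-dimethyl-3-[(trifluoromethanesulfonyl)oxy]cyclopent-2-en-1-yl]acetate | COC(=O)C[C@@H]1C=C(OS(=O)(=O)C(F)(F)F)CC1(C)C | intermediate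
5 | methyl 2-[(1R)-3,5,5-trimethylcyclopent-2-en-1-yl]acetate | COC(=O)C[C@@H]1C=C(C)CC1(C)C | intermediate
6 | methyl 2-[(1S,2R,3R)-2-bromo-3-hydroxy-3,5,5-trimethylcyclopentyl]acetate (not isolated) | Br[C@@H]1[C@@H](CC(=O)OC)C(C)(C)C[C@@]1(C)O | intermediate
7 | methyl 2-[(1S,2S,5R)-3,3,5-trimethyl-6-oxabicyclo[3.1.0]hexan-2-yl]acetate | C[C@@]12CC(C)(C)[C@H](CC(=O)OC)[C@@H]1O2 | intermediate
8 | prop-1-yn-1-yllithium | CC#C[Li] | starting material
9 | methyl 2-[(1R,2S,3R)-3-hydroxy-3,5,5-trimethyl-2-(prop-1-yn-1-yl)cyclopentyl]acetate | CC#C[C@@H]1[C@@H](CC(=O)OC)C(C)(C)C[C@@]1(C)O | intermediate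
10 | methyl 2-[(1R,2S,3R)-3,5,5-trimethyl-2-(prop-1-yn-1-yl)-3-[(triethylsilyl)oxy]cyclopentyl]acetate | CC#C[C@@H]1[C@@H](CC(=O)OC)C(C)(C)C[C@@]1(C)O[Si](CC)(CC)CC | intermediate
11 | N-methoxy-N-methyl-2-[(1R,2S,3R)-3,5,5-trimethyl-2-(prop-1-yn-1-yl)-3-[(triethylsilyl)oxy]cyclopentyl]acetamide | CC#C[C@@H]1[C@@H](CC(=O)N(C)OC)C(C)(C)C[C@@]1(C)O[Si](CC)(CC)CC | intermediate
12 | (4-bromophenoxy)tri(propan-2-yl)silane | Brc1ccc(O[Si](C(C)C)(C(C)C)C(C)C)cc1 | starting material
13 | {4-[(triisopropylsilyl)oxy]phenyl}lithium (not isolated) | [Li]c1ccc(O[Si](C(C)C)(C(C)C)C(C)C)cc1 | intermediate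
14 | 2-[(1R,2S,3R)-3,5,5-trimethyl-2-(prop-1-yn-1-yl)-3-[(triethylsilyl)oxy]cyclopentyl]-1-{4-[(triisopropylsilyl)oxy]phenyl}ethan-1-one | CC#C[C@@H]1[C@@H](CC(=O)c2ccc(O[Si](C(C)C)(C(C)C)C(C)C)cc2)C(C)(C)C[C@@]1(C)O[Si](CC)(CC)CC | intermediate
15 | 3-bromoprop-1-ene | C=CCBr | starting material
16 | (2S)-2-[(1S,2S,3R)-3,5,5-trimethyl-2-(prop-1-yn-1-yl)-3-[(triethylsilyl)oxy]cyclopentyl]-1-{4-[(triisopropylsilyl)oxy]phenyl}pent-4-en-1-one | CC#C[C@@H]1[C@@H]([C@H](CC=C)C(=O)c2ccc(O[Si](C(C)C)(C(C)C)C(C)C)cc2)C(C)(C)C[C@@]1(C)O[Si](CC)(CC)CC | intermediate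
17 | (3S)-4-oxo-3-[(1S,2S,3R)-3,5,5-trimethyl-2-(prop-1-yn-1-yl)-3-[(triethylsilyl)oxy]cyclopentyl]-4-{4-[(triisopropylsilyl)oxy]phenyl}butanal | CC#C[C@@H]1[C@@H]([C@H](CC=O)C(=O)c2ccc(O[Si](C(C)C)(C(C)C)C(C)C)cc2)C(C)(C)C[C@@]1(C)O[Si](CC)(CC)CC | intermediate
18 | (2R,3Z)-4-[(tert-butyldimethylsilyl)oxy]-2-[(1S,2S,3R)-3,5,5-trimethyl-2-(prop-1-yn-1-yl)-3-[(triethylsilyl)oxy]cyclopentyl]-1-{4-[(triisopropylsilyl)oxy]phenyl}but-3-en-1-one | CC#C[C@@H]1[C@@H]([C@H](/C=C\O[Si](C)(C)C(C)(C)C)C(=O)c2ccc(O[Si](C(C)C)(C(C)C)C(C)C)cc2)C(C)(C)C[C@@]1(C)O[Si](CC)(CC)CC | intermediate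
19 | (1R,3aS,4R,5S,7aR)-1,3,3,6-tetramethyl-1-[(triethylsilyl)oxy]-4-{4-[(triisopropylsilyl)oxy]benzoyl}-2,3,3a,4,5,7a-hexahydro-1H-indene-5-carbaldehyde | CC1=C[C@@H]2[C@@H]([C@@H](C(=O)c3ccc(O[Si](C(C)C)(C(C)C)C(C)C)cc3)[C@@H]1C=O)C(C)(C)C[C@@]2(C)O[Si](CC)(CC)CC | intermediate
20 | {(1R,3aS,4R,5R,7aR)-5-ethynyl-1,3,3,6-tetramethyl-1-[(triethylsilyl)oxy]-2,3,3a,4,5,7a-hexahydro-1H-inden-4-yl}{4-[(triisopropylsilyl)oxy]phenyl}methanone | CC1=C[C@@H]2[C@@H]([C@@H](C(=O)c3ccc(O[Si](C(C)C)(C(C)C)C(C)C)cc3)[C@@H]1C#C)C(C)(C)C[C@@]2(C)O[Si](CC)(CC)CC | intermediate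
21 | (Z)-1,2-dichloroethene | Cl/C=C\Cl | starting material
22 | {(1R,3aS,4R,5S,7aR)-5-[(3Z)-4-chlorobut-3-en-1-yn-1-yl]-1,3,3,6-tetramethyl-1-[(triethylsilyl)oxy]-2,3,3a,4,5,7a-hexahydro-1H-inden-4-yl}{4-[(triisopropylsilyl)oxy]phenyl}methanone | CC1=C[C@@H]2[C@@H]([C@@H](C(=O)c3ccc(O[Si](C(C)C)(C(C)C)C(C)C)cc3)[C@@H]1C#C/C=C\Cl)C(C)(C)C[C@@]2(C)O[Si](CC)(CC)CC | intermediate
23 | (S)-{(1R,3aR,4R,5S,7aR)-5-[(3Z)-4-chlorobut-3-en-1-yn-1-yl]-1,3,3,6-tetramethyl-1-[(triethylsilyl)oxy]-2,3,3a,4,5,7a-hexahydro-1H-inden-4-yl}{4-[(triisopropylsilyl)oxy]phenyl}methanol | CC1=C[C@@H]2[C@@H]([C@@H]([C@H](O)c3ccc(O[Si](C(C)C)(C(C)C)C(C)C)cc3)[C@@H]1C#C/C=C\Cl)C(C)(C)C[C@@]2(C)O[Si](CC)(CC)CC | intermediate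
24 | propanal | CCC=O | starting material
25 | 3-(trimethylsilyl)prop-2-ynal | C[Si](C)(C)C#CC=O | starting material
26 | (2S,3R)-3-hydroxy-2-methyl-5-(trimethylsilyl)pent-4-ynal | C[Si](C)(C)C#C[C@H](O)[C@H](C)C=O | intermediate
27 | (2S,3R)-3-[(tert-butyldimethylsilyl)oxy]-2-methyl-5-(trimethylsilyl)pent-4-ynal | C[Si](C)(C)C#C[C@H](O[Si](C)(C)C(C)(C)C)[C@H](C)C=O | intermediate
28 | (+)-B-allyldiisopinocampheylborane, from (−)-α-pinene | C=CCB([C@H]1C[C@H]2C[C@@H]([C@@H]1C)C2(C)C)[C@H]1C[C@H]2C[C@@H]([C@@H]1C)C2(C)C | starting material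
29 | (4R,5R,6R)-6-[(tert-butyldimethylsilyl)oxy]-5-methyl-8-(trimethylsilyl)oct-1-en-7-yn-4-ol | C[Si](C)(C)C#C[C@H](O[Si](C)(C)C(C)(C)C)[C@H](C)[C@H](O)CC=C | intermediate
30 | (4R,5R,6R)-4,6-bis[(tert-butyldimethylsilyl)oxy]-5-methyl-8-(trimethylsilyl)oct-1-en-7-yne | C[Si](C)(C)C#C[C@H](O[Si](C)(C)C(C)(C)C)[C@H](C)[C@H](O[Si](C)(C)C(C)(C)C)CC=C | intermediate
31 | 2-methylprop-2-enal | CC(=C)C=O | starting material
32 | (2E,5R,6R,7R)-5,7-bis[(tert-butyldimethylsilyl)oxy]-2,6-dimethyl-9-(trimethylsilyl)non-2-en-8-ynal | C[Si](C)(C)C#C[C@H](O[Si](C)(C)C(C)(C)C)[C@H](C)[C@H](O[Si](C)(C)C(C)(C)C)C/C=C(\C)C=O | intermediate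
33 | methyl (2Z,4E,7R,8R,9R)-7,9-bis[(tert-butyldimethylsilyl)oxy]-4,8-dimethyl-11-(trimethylsilyl)undeca-2,4-dien-10-ynoate | C[Si](C)(C)C#C[C@H](O[Si](C)(C)C(C)(C)C)[C@H](C)[C@H](O[Si](C)(C)C(C)(C)C)C/C=C(C)/C=C\C(=O)OC | intermediate
34 | (2Z,4E,7R,8R,9R)-7,9-bis[(tert-butyldimethylsilyl)oxy]-4,8-dimethylundeca-2,4-dien-10-ynoic acid | C#C[C@H](O[Si](C)(C)C(C)(C)C)[C@H](C)[C@H](O[Si](C)(C)C(C)(C)C)C/C=C(C)/C=C\C(=O)O | intermediate
35 | (Z)-enediyne acid: 23 joined at C14 to C15 of 34 (C11≡C12–C13H=C14H–C15≡C16); TES on C9–O, TBS on C17–O and C19–O, TIPS on the phenol, C10–OH and CO2H free; stereocentres as in the target | CC1=C[C@@H]2[C@@H]([C@@H]([C@H](O)c3ccc(O[Si](C(C)C)(C(C)C)C(C)C)cc3)[C@@H]1C#C/C=C\C#C[C@H](O[Si](C)(C)C(C)(C)C)[C@H](C)[C@H](O[Si](C)(C)C(C)(C)C)C/C=C(C)/C=C\C(=O)O)C(C)(C)C[C@@]2(C)O[Si](CC)(CC)CC | intermediate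
36 | tetrasilylated target: (11Z,13Z,15Z)-triene acid with TES on C9–O, TBS on C17–O and C19–O, TIPS on the phenol | CC1=C[C@@H]2[C@@H]([C@@H]([C@H](O)c3ccc(O[Si](C(C)C)(C(C)C)C(C)C)cc3)[C@@H]1\C=C/C=C\C=C/[C@H](O[Si](C)(C)C(C)(C)C)[C@H](C)[C@H](O[Si](C)(C)C(C)(C)C)C/C=C(C)/C=C\C(=O)O)C(C)(C)C[C@@]2(C)O[Si](CC)(CC)CC | intermediate
37 | (2Z,4E,7R,8R,9S,10Z,12Z,14Z)-7,9-dihydroxy-15-[(1R,3aR,4R,5S,7aR)-1-hydroxy-4-[(S)-hydroxy(4-hydroxyphenyl)methyl]-1,3,3,6-tetramethyl-2,3,3a,4,5,7a-hexahydro-1H-inden-5-yl]-4,8-dimethylpentadeca-2,4,10,12,14-pentaenoic acid | CC1=C[C@@H]2[C@@H]([C@@H]([C@H](O)c3ccc(O)cc3)[C@@H]1\C=C/C=C\C=C/[C@H](O)[C@H](C)[C@H](O)C/C=C(C)/C=C\C(=O)O)C(C)(C)C[C@@]2(C)O | target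

**Count and risks**

Total step count: 25. Longest linear sequence: 18 steps (steps 1 to 15, then 23 to 25); the side chain takes 7 steps (16 to 22).

Steps most likely to fail:

Step 12. The enol ether may lose its silyl group before it cyclizes, the aryl ketone oxygen may attack the activated alkyne, closure may leak into the 5-exo mode, or facial control at C6 may be incomplete. The fallback sets out from 18 and replaces gold π-acid catalysis by stoichiometric halonium activation: bis(pyridine)iodonium tetrafluoroborate with HBF4·OEt2 in CH2Cl2 at −60 °C should close the same C1–C6 bond by iodo-carbocyclization and give the 7-iodo analogue of 19 (iodine on C2) F1. Hydrodeiodination with Bu3SnH and catalytic Pd(PPh3)4 in THF then comes back to 19.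

Step 13. The basic medium may epimerize C6, move the C1=C2 bond into conjugation with the aldehyde before homologation, or cleave the aryl silyl ether. The fallback sets out from 19: Stork–Zhao olefination with the ylide from (iodomethyl)triphenylphosphonium iodide and NaHMDS (THF/HMPA, −78 °C) should give the (Z)-2-iodovinyl analogue of 19 F2. Anti-elimination of HI with DBU (toluene, 60 °C), which also equilibrates C5 to the equatorial aroyl isomer, comes back to 20.

Step 1. Conversion may be low and facial selectivity poor at a β-carbon next to a quaternary centre. The fallback sets out from 1: Michael addition of dimethyl malonate under heterobimetallic catalysis by lithium aluminium bis(binaphthoxide), LiAl(C20H12O2)2, should give dimethyl 2-[(1S)-2,2-dimethyl-4-oxocyclopentyl]propanedioate F3. Krapcho demethoxycarbonylation (NaCl, wet DMSO, 150 °C) gives methyl 2-[(1S)-2,2-dimethyl-4-oxocyclopentyl]acetate F4. Kinetic deprotonation at the α-methylene remote from the gem-dimethyl group (LiHMDS, THF, −78 °C) and trapping with PhNTf2 comes back to 4.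

Further compounds
F1 | step 12 | (1R,3aR,4R,5S,7aR)-7-iodo-1,3,3,6-tetramethyl-1-[(triethylsilyl)oxy]-4-{4-[(triisopropylsilyl)oxy]benzoyl}-2,3,3a,4,5,7a-hexahydro-1H-indene-5-carbaldehyde (spatial arrangement as in 19) | CC1=C(I)[C@@H]2[C@@H]([C@@H](C(=O)c3ccc(O[Si](C(C)C)(C(C)C)C(C)C)cc3)[C@@H]1C=O)C(C)(C)C[C@@]2(C)O[Si](CC)(CC)CC
F2 | step 13 | {5-[(Z)-2-iodoethenyl]-1,3,3,6-tetramethyl-1-[(triethylsilyl)oxy]-2,3,3a,4,5,7a-hexahydro-1H-inden-4-yl}{4-[(triisopropylsilyl)oxy]phenyl}methanone (ring stereocentres as in 19) | CC1=C[C@@H]2[C@@H]([C@@H](C(=O)c3ccc(O[Si](C(C)C)(C(C)C)C(C)C)cc3)[C@@H]1/C=C\I)C(C)(C)C[C@@]2(C)O[Si](CC)(CC)CC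
F3 | step 1 | dimethyl 2-[(1S)-2,2-dimethyl-4-oxocyclopentyl]propanedioate | COC(=O)C(C(=O)OC)[C@@H]1CC(=O)CC1(C)C
F4 | step 1 | methyl 2-[(1S)-2,2-dimethyl-4-oxocyclopentyl]acetate | COC(=O)C[C@@H]1CC(=O)CC1(C)C
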